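The numbers in the tables were computed for an exercise, and the scatter is random.

If a closed flask levels off, the figure to argue over is what a stirred tank gives up against that level, said the chair, opening the meeting on Z and its product X.

| flask | Z | remark | time |
|---|---|---|---|
| Thursday's | 0.080 M | run made earlier |  |
| Monday's | 0.040 M | run made earlier |  |
| elm | 0.080 M | a single well-mixed tank run continuously and read at steady state, 6.0 h in it on average |  |
| ash | 0.080 M | one stirred flow tank at steady state, fed with the mixture as stated, mean residence time 18.0 h |  |
| cedar | 0.080 M | everything together in a closed stirred flask, run for 6.0 h | 6.0 h |
| birch | 0.080 M | a tube with plug flow, the mixed feed as stated, residence time 6.0 h | 6.0 h |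

| Thursday's: time / h | Thursday's: X / % | Monday's: time / min | Monday's: X / % |
|---|---|---|---|
| 0.250 | 7.4 | 15.0 | 11.1 |
| 0.667 | 18.1 | 40.0 | 19.4 |
| 1.50 | 27.6 | 80.0 | 23.5 |
| 4.00 | 27.9 | 120 | 28.0 |

(standard deviation of a reading: 1 percentage point)

- the stated concentrations are those of everything mixed, before any reaction; amounts are the same in each set-up
- the earlier runs were made in a closed, stirred flask

1. the set-up with the highest amount of X at the outlet or at the end, in percent of the Z put in ("none" if the first two lie within 2 percentage points) (elm / ash / cedar / birch / none)
2. amount of X at the outlet or at the end, in percent of the Z put in, elm
3. amount of X at the outlet or at the end, in percent of the Z put in, ash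
4. amount of X at the outlet or at the end, in percent of the Z put in, cedar
5. amount of X at the outlet or at the end, in percent of the Z put in, birch

The kineticist read Thursday's run at both ends. At the long end, its last two readings put the level at 27.7% of the charge. At the short end, its second reading, taken as an exponential approach to that level, gave an approach constant of 1.58 h⁻¹. The process chemist added that Monday's run, at half the Z, read 28.0% of its charge at its last reading, which agrees with that level within the scatter.

The kineticist then joined the two ends. A tank with a brief stay gains the level times the approach constant times the residence time, and a tank with a long stay comes to the level. The join is the level times that product over one plus that product. What remains is the back-mixing deficit, the level divided by one plus the product. On this reckoning, which is the kineticist's own, elm falls short by 2.6 percentage points and ash by 0.94 points, and the ash deficit is less than the margin of 2 points.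

The forecaster reported elm 25.1%, ash 26.9%, cedar 27.9%, birch 27.9% and best none, on the ground that “6 h in the flask or the plug-flow tube is effectively complete”.

The simulation gave elm 25.7%, ash 27.7%, cedar 28.2%, birch 28.2% and best none.

    Z → L (k = 0.130 h⁻¹)
    Z → X (k = 0.490 h⁻¹)
    L → J (k = 0.0710 h⁻¹)
    X ⇌ Q (K = 1.30, k = 0.940 h⁻¹)
    Z ⇌ E (K = 1.70, k = 0.180 h⁻¹)
    E → J (k = 0.190 h⁻¹)

Elm stood 2.5 points below cedar against a deficit of 2.6 points, and ash stood 0.50 points below cedar against 0.94 points. For the elm tank at ten times its residence time the deficit comes to 0.29 points, and that tank gives 28.6%, against 29.0% in cedar left as long. The main reason cedar stops at 28.2% is the turning of X into Q, both ways, with thermodynamic control of the split between X and Q: without that step cedar gives 63.8%. Take away one part of that step, the way back from Q to X, and the answer to best changes, with cedar ending at 2.28%.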